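**Retrosynthetic overview**
- Target 14 is a (2S,4S)-3',4',7-trihydroxyflavan (rings A, B, C; 2,4-cis) joined from C4 to C8 of (+)-catechin (rings D, E, F); the last step is hydrogenolysis of octabenzyl ether 13.
- Two bonds are made in one flask: C4–C8 of ring D (8-lithiated perbenzylcatechin plus β-aryloxy aldehyde 9), then C4–C4a, which closes ring C by cationic Friedel–Crafts cyclisation.
- Enabling feature: C4 is a doubly benzylic methine. Ring D has oxygens ortho (O1, 7-O) and para (5-O) to C8, so a C4 cation forms readily; C4a of ring A is para to the 7-oxygen and ortho to O1, the most nucleophilic carbon of a resorcinol ether; C2 in the same six-membered ring directs C4.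
- Aldehyde 9: the O1–C2 aryl ether comes from copper-catalysed O-arylation (retention) of an (S)-homoallylic alcohol made by Brown allylation; C4 is unveiled by alkene cleavage.
- Ring order: rings D, E, F come intact from (+)-catechin, rings A and B are bought as arenes, ring C is formed last.

Key step: step 7

Remark: the descriptors are read as a 2,4-cis upper flavan (2S,4S) on (2R,3S)-catechin; 1-(benzyloxy)-3-iodobenzene and (−)-Ipc2B(allyl) solution are taken as purchasable.

**Route**

Step 1
Reactants: 1 (+)-catechin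
Product: 2 5,7,3',4'-tetra-O-benzylcatechin
Conditions: BnBr (4.4 equiv), K2CO3, DMF, 0 °C → rt
Reagents that add atoms: benzyl bromide, BrCc1ccccc1
Why: Williamson etherification with a carbonate base should cap the four phenols and leave the aliphatic 3-OH and both stereocentres untouched.

Step 2
Reactants: 2 5,7,3',4'-tetra-O-benzylcatechin
Product: 3 penta-O-benzylcatechin
Conditions: NaH, BnBr, n-Bu4NI (cat.), THF/DMF, 0 °C → rt
Reagents that add atoms: benzyl bromide, BrCc1ccccc1
Why: Williamson benzylation of the secondary alkoxide; with all phenols capped, no quinone-methide pathway for C2 epimerisation remains.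

Step 3
Reactants: 3 penta-O-benzylcatechin
Product: 4 8-bromo-penta-O-benzylcatechin
Conditions: NBS (1.0 equiv), CH2Cl2, −78 °C → rt
Reagents that add atoms: N-bromosuccinimide, O=C1CCC(=O)N1Br
Why: Electrophilic aromatic bromination of the phloroglucinol-type ring D should go to C8, the less hindered free position (C6 lies between two benzyloxy groups), as is established for perbenzylated flavan-3-ols.

Step 4
Reactants: 5 3,4-bis(benzyloxy)benzaldehyde
Product: 6 (S)-1-[3,4-bis(benzyloxy)phenyl]but-3-en-1-ol
Conditions: (−)-Ipc2B(allyl), Et2O, −78 °C; then NaOH, H2O2, 0 °C → rt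
Reagents that add atoms: (−)-B-allyldiisopinocampheylborane (from (+)-α-pinene), C=CCB(C1CC2CC(C1C)C2(C)C)C1CC2CC(C1C)C2(C)C
Why: Brown asymmetric allylboration through a chair Zimmerman–Traxler transition state; the reagent from (+)-α-pinene adds allyl to the Si face of aryl aldehydes and so sets the (S) carbinol that becomes C2.

Step 5
Reactants: 6 (S)-1-[3,4-bis(benzyloxy)phenyl]but-3-en-1-ol; 7 1-(benzyloxy)-3-iodobenzene
Product: 8 1-(benzyloxy)-3-{[(1S)-1-[3,4-bis(benzyloxy)phenyl]but-3-en-1-yl]oxy}benzene
Conditions: CuI (10 mol%), 3,4,7,8-tetramethyl-1,10-phenanthroline (20 mol%), Cs2CO3, 4 Å MS, toluene, 100 °C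
Reagents that add atoms: none
Why: Ullmann-type copper-catalysed C–O coupling of an aliphatic alcohol with an aryl iodide forms the O1–C(aryl) bond without breaking the carbinol C–O bond, so the (S) centre is carried over with retention.

Step 6
Reactants: 8 1-(benzyloxy)-3-{[(1S)-1-[3,4-bis(benzyloxy)phenyl]but-3-en-1-yl]oxy}benzene
Product: 9 (3S)-3-[3,4-bis(benzyloxy)phenyl]-3-[3-(benzyloxy)phenoxy]propanal
Conditions: OsO4 (2 mol%), NaIO4, 2,6-lutidine, dioxane/H2O (3:1), rt; crude aldehyde used at once
Reagents that add atoms: osmium tetroxide (catalytic oxygen transfer), O=[Os](=O)(=O)=O; sodium periodate (terminal oxidant), [Na+].[O-]I(=O)(=O)=O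
Why: Lemieux–Johnson oxidative cleavage is selective for the terminal alkene over the electron-rich arenes, and the buffered medium and immediate use should limit β-elimination of the aryloxide; no stereocentre is touched.

Step 7
Reactants: 4 8-bromo-penta-O-benzylcatechin; 9 (3S)-3-[3,4-bis(benzyloxy)phenyl]-3-[3-(benzyloxy)phenoxy]propanal
Product: 13 octa-O-benzyl-(2S)-3',4',7-trihydroxyflavan-(4α→8)-catechin, via 8-lithio-penta-O-benzylcatechin 10 (not isolated), via epimeric C4 carbinol 11 (not isolated), via C4 benzylic cation 12 (not isolated)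
Conditions: n-BuLi (1.05 equiv), THF, −78 °C; then 9, −78 °C; then CF3CO2H (5 equiv), CH2Cl2, −78 → −10 °C
Reagents that add atoms: none
Why: Bromine–lithium exchange at C8 of 4 gives aryllithium 10, whose 1,2-addition to aldehyde 9 forms the C4–C8 bond to ring D and gives carbinol 11 as a mixture of C4 epimers; on acidification the hydroxyl leaves from this 2,4,6-trioxygenated benzylic position to give the quinone-methide-like cation 12, which is captured by the tethered resorcinol ether ring at the carbon para to its benzyloxy group and ortho to the ether oxygen (the future C4a), and proton loss restores the arene. The closest known reaction types are the addition of 8-lithiated perbenzylated flavan-3-ols to carbonyl compounds and the dehydrative intramolecular Friedel–Crafts alkylation of electron-rich benzylic alcohols to 4-arylchromans. Ring C closes in a six-membered mode in which the attacking C4a=C8a bond of ring A lies inside the new ring (6-endo with respect to the arene) while the cationic carbon carries its stabilising aryl group outside it. The new stereocentre C4 is set by the existing C2 centre through a chair-like transition state with the C2 aryl group pseudo-equatorial and the bulky catechin unit on the planar cation pointing away from the face of ring A, which leads to the 2,4-cis (2S,4S) product; both carbinol epimers pass through the same cation, so the step is stereoconvergent. The step needs chemoselective ionisation at C4 over the C2 aryl ether, secured by three ortho/para oxygens on ring D against one para oxygen on ring B and by a weak acid at low temperature. It also needs attack at C4a rather than at the carbon between the two oxygens of ring A or a five-membered closure by ring B, secured by sterics and by the double activation of C4a, and the link to C8 rather than C6 of ring D follows from the position of the bromine atom in 4.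

Step 8
Reactants: 13 octa-O-benzyl-(2S)-3',4',7-trihydroxyflavan-(4α→8)-catechin
Product: 14 (2S)-3',4',7-trihydroxyflavan-(4α→8)-catechin (target)
Conditions: H2 (1 atm), Pd(OH)2/C, THF/MeOH, rt
Reagents that add atoms: none
Why: Hydrogenolysis of the eight benzyl ethers over Pd(OH)2 on carbon is the standard end game for perbenzylated proanthocyanidins and should leave the ring C–O bonds at C2, the doubly benzylic C4–H and all four stereocentres intact.

**Compound list**

1 | (+)-catechin, (2R,3S)-2-(3,4-dihydroxyphenyl)chromane-3,5,7-triol | Oc1cc(O)c2c(c1)O[C@H](c1ccc(O)c(O)c1)[C@@H](O)C2 | starting material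
2 | (2R,3S)-5,7-bis(benzyloxy)-2-[3,4-bis(benzyloxy)phenyl]chroman-3-ol (5,7,3',4'-tetra-O-benzylcatechin) | c1ccccc1COc1cc(OCc2ccccc2)c2c(c1)O[C@H](c1ccc(OCc3ccccc3)c(OCc3ccccc3)c1)[C@@H](O)C2 | intermediate
3 | (2R,3S)-3,5,7-tris(benzyloxy)-2-[3,4-bis(benzyloxy)phenyl]chromane (penta-O-benzylcatechin) | c1ccccc1COc1cc(OCc2ccccc2)c2c(c1)O[C@H](c1ccc(OCc3ccccc3)c(OCc3ccccc3)c1)[C@@H](OCc1ccccc1)C2 | intermediate
4 | (2R,3S)-3,5,7-tris(benzyloxy)-2-[3,4-bis(benzyloxy)phenyl]-8-bromochromane | c1ccccc1COc1cc(OCc2ccccc2)c2c(c1Br)O[C@H](c1ccc(OCc3ccccc3)c(OCc3ccccc3)c1)[C@@H](OCc1ccccc1)C2 | intermediate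
5 | 3,4-bis(benzyloxy)benzaldehyde | O=Cc1ccc(OCc2ccccc2)c(OCc2ccccc2)c1 | starting material
6 | (S)-1-[3,4-bis(benzyloxy)phenyl]but-3-en-1-ol | O[C@H](c1ccc(OCc2ccccc2)c(OCc2ccccc2)c1)CC=C | intermediate
7 | 1-(benzyloxy)-3-iodobenzene | Ic1cccc(OCc2ccccc2)c1 | starting material
8 | 1-(benzyloxy)-3-{[(1S)-1-[3,4-bis(benzyloxy)phenyl]but-3-en-1-yl]oxy}benzene | c1ccccc1COc1cccc(c1)O[C@H](c1ccc(OCc3ccccc3)c(OCc3ccccc3)c1)CC=C | intermediate
9 | (3S)-3-[3,4-bis(benzyloxy)phenyl]-3-[3-(benzyloxy)phenoxy]propanal | c1ccccc1COc1cccc(c1)O[C@H](c1ccc(OCc3ccccc3)c(OCc3ccccc3)c1)CC=O | intermediate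
10 | 8-lithio-penta-O-benzylcatechin | c1ccccc1COc1cc(OCc2ccccc2)c2c(c1[Li])O[C@H](c1ccc(OCc3ccccc3)c(OCc3ccccc3)c1)[C@@H](OCc1ccccc1)C2 | intermediate
11 | (3S)-3-[3,4-bis(benzyloxy)phenyl]-3-[3-(benzyloxy)phenoxy]-1-(penta-O-benzylcatechin-8-yl)propan-1-ol, both C1 epimers | c1ccccc1COc1cccc(c1)O[C@H](c1ccc(OCc3ccccc3)c(OCc3ccccc3)c1)CC(O)c1c(OCc3ccccc3)cc(OCc3ccccc3)c2c1O[C@H](c1ccc(OCc3ccccc3)c(OCc3ccccc3)c1)[C@@H](OCc1ccccc1)C2 | intermediate
12 | benzylic cation at C4 derived from 11 | c1ccccc1COc1cccc(c1)O[C@H](c1ccc(OCc3ccccc3)c(OCc3ccccc3)c1)C[CH+]c1c(OCc3ccccc3)cc(OCc3ccccc3)c2c1O[C@H](c1ccc(OCc3ccccc3)c(OCc3ccccc3)c1)[C@@H](OCc1ccccc1)C2 | intermediate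
13 | (2S,4S)-7-(benzyloxy)-2-[3,4-bis(benzyloxy)phenyl]-4-{(2R,3S)-3,5,7-tris(benzyloxy)-2-[3,4-bis(benzyloxy)phenyl]chroman-8-yl}chromane | c1ccccc1COc1ccc2c(c1)O[C@H](c1ccc(OCc3ccccc3)c(OCc3ccccc3)c1)C[C@@H]2c1c(OCc3ccccc3)cc(OCc3ccccc3)c2c1O[C@H](c1ccc(OCc3ccccc3)c(OCc3ccccc3)c1)[C@@H](OCc1ccccc1)C2 | intermediate
14 | (2R,3S)-2-(3,4-dihydroxyphenyl)-8-[(2S,4S)-2-(3,4-dihydroxyphenyl)-7-hydroxychroman-4-yl]chromane-3,5,7-triol | Oc1ccc2c(c1)O[C@H](c1ccc(O)c(O)c1)C[C@@H]2c1c(O)cc(O)c2c1O[C@H](c1ccc(O)c(O)c1)[C@@H](O)C2 | target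

**Step count and risks**

Total steps: 8. Longest linear sequence: 5 (steps 1, 2, 3, 7, 8, or equally 4, 5, 6, 7, 8).

Steps most likely to fail:

1. Step 7. The hindered aryllithium may deprotonate the aldehyde, which then expels the aryloxide. The C2 aryl ether may ionise in competition with the C4 carbinol and erode the C2 configuration. The ring closure may also show insufficient facial discrimination. The fallback sets out from aldehyde 9 (with bromide 4) and returns at 13. It closes ring C through the same C4a–C4 bond but sets C4 by hydride delivery instead. Pinnick oxidation of 9 (NaClO2, NaH2PO4, 2-methyl-2-butene, t-BuOH/H2O) should give (3S)-3-[3,4-bis(benzyloxy)phenyl]-3-[3-(benzyloxy)phenoxy]propanoic acid F1. Intramolecular Friedel–Crafts acylation ((CF3CO)2O, CH2Cl2, 0 °C) should close ring C to (2S)-7-(benzyloxy)-2-[3,4-bis(benzyloxy)phenyl]chroman-4-one F2. Aryllithium 10, made from 4 as in step 7, should add to the C4 ketone at −78 °C to give the tertiary 4-aryl-flavan-4-ol F3. Ionic hydrogenation (Et3SiH, CF3CO2H, CH2Cl2, −78 °C) should deliver hydride to the 4-aryl cation from the face opposite the C2 aryl group, leaving the catechin unit cis to it and giving 13.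

2. Step 5. Coupling of the hindered secondary benzylic alkoxide may be sluggish, with competing oxidation of the alkoxide to the ketone and reduction of the aryl iodide. The fallback sets out from aldehyde 5 and returns at 8. Allylation with the antipodal reagent (+)-Ipc2B(allyl) should give (R)-1-[3,4-bis(benzyloxy)phenyl]but-3-en-1-ol F4. Mitsunobu etherification with commercial 3-(benzyloxy)phenol (PPh3, DIAD, toluene, −20 → 0 °C) should then form the aryl ether with inversion to give 8; low temperature and a non-polar solvent are chosen to hold back ionisation of the electron-rich benzylic centre.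

3. Step 6. The aldehyde may lose the aryloxide by β-elimination (retro-oxa-Michael) in the buffered aqueous medium, or be over-oxidised. The fallback sets out from alkene 8 and returns at 9. Upjohn dihydroxylation (K2OsO4·2H2O cat., N-methylmorpholine N-oxide, acetone/H2O) should give the storable (4S)-4-[3,4-bis(benzyloxy)phenyl]-4-[3-(benzyloxy)phenoxy]butane-1,2-diol F5 as a mixture at C2. Criegee cleavage with Pb(OAc)4 in anhydrous CH2Cl2 at 0 °C, followed by filtration, should release 9 under base-free conditions immediately before step 7.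

**Further compounds**

F1 | step 7 | (3S)-3-[3,4-bis(benzyloxy)phenyl]-3-[3-(benzyloxy)phenoxy]propanoic acid | c1ccccc1COc1cccc(c1)O[C@H](c1ccc(OCc3ccccc3)c(OCc3ccccc3)c1)CC(=O)O
F2 | step 7 | (2S)-7-(benzyloxy)-2-[3,4-bis(benzyloxy)phenyl]chroman-4-one | c1ccccc1COc1ccc2c(c1)O[C@H](c1ccc(OCc3ccccc3)c(OCc3ccccc3)c1)CC2=O
F3 | step 7 | (2S)-7-(benzyloxy)-2-[3,4-bis(benzyloxy)phenyl]-4-(penta-O-benzylcatechin-8-yl)chroman-4-ol, C4 epimers | c1ccccc1COc1ccc2c(c1)O[C@H](c1ccc(OCc3ccccc3)c(OCc3ccccc3)c1)CC2(O)c1c(OCc3ccccc3)cc(OCc3ccccc3)c2c1O[C@H](c1ccc(OCc3ccccc3)c(OCc3ccccc3)c1)[C@@H](OCc1ccccc1)C2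
F4 | step 5 | (R)-1-[3,4-bis(benzyloxy)phenyl]but-3-en-1-ol | O[C@@H](c1ccc(OCc2ccccc2)c(OCc2ccccc2)c1)CC=C
F5 | step 6 | (4S)-4-[3,4-bis(benzyloxy)phenyl]-4-[3-(benzyloxy)phenoxy]butane-1,2-diol, C2 epimers | c1ccccc1COc1cccc(c1)O[C@H](c1ccc(OCc3ccccc3)c(OCc3ccccc3)c1)CC(O)CO
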